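**Plan**
- Enabling feature: in the target, the hydroxymethyl carbon on C3 and the benzylic carbon on C4 of the oxolane ring are cis to each other and trans to the aryl group on C2. This is the pattern a two-carbon bridge leaves when it is laid across a C3=C4 double bond from the face opposite the aryl group.
- Retrosynthesis: CH2OH goes back to CO2H and the benzylic CH2 to an acyloxy-bearing carbon. These two carbons are rejoined (reverse Baeyer–Villiger) into a cyclobutanone fused on C3–C4. Then the benzylic C–aryl bond is cut, then the C3–C(=O) and C4–C bonds of the four-membered ring, and last the C2–aryl bond.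
- Forward: the oxolane ring is bought as 2,3-dihydrofuran and arylated at C2. The cyclobutanone ring is fused on, arylated at its CH2 and opened by oxygen insertion, and the lactone is taken down to the acid and then the alcohol.
- Stereochemistry: C2 comes from the ligand-controlled Heck arylation. C3 and C4 come from the suprafacial ketene addition anti to the aryl group and are not touched afterwards.

Key step: step 3

Assumption: the (R)-configured tert-butyl-PHOX ligand is taken to give (S)-4, by analogy with phenyl triflate, where the (S)-ligand gives the (R)-product and the CIP ranking at C2 is the same; if the sense is reversed for this aryl group, the antipodal ligand is used.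

**Step 1**
Reactants: 1 4-(benzyloxy)-3-methoxyphenol
Product: 2 4-(benzyloxy)-3-methoxyphenyl trifluoromethanesulfonate
Conditions: Tf2O, pyridine, CH2Cl2, 0 °C
Reagents that add atoms: trifluoromethanesulfonic anhydride, O=S(=O)(OS(=O)(=O)C(F)(F)F)C(F)(F)F
Why: O-sulfonylation of a phenol with triflic anhydride and an amine base is routine, and the benzyl and methyl ethers are inert to it.

**Step 2**
Reactants: 2 4-(benzyloxy)-3-methoxyphenyl trifluoromethanesulfonate; 3 2,3-dihydrofuran (excess)
Product: 4 (S)-2-[4-(benzyloxy)-3-methoxyphenyl]-2,5-dihydrofuran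
Conditions: Pd2(dba)3 (3 mol%), (R)-t-Bu-PHOX (7 mol%), i-Pr2NEt, THF, 70 °C
Reagents that add atoms: none
Why: Enantioselective Heck arylation: the cationic arylpalladium species adds syn across the enol ether with the aryl group going to the oxygen-bearing carbon, β-hydride elimination away from that carbon and rapid release of the alkene from the P,N-ligated metal leave the unisomerised 2,5-dihydrofuran, and the tert-butyl oxazoline selects the alkene face and so sets C2 as S.

**Step 3**
Reactants: 4 (S)-2-[4-(benzyloxy)-3-methoxyphenyl]-2,5-dihydrofuran; 5 trichloroacetyl chloride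
Product: 7 (1R,4S,5S)-4-[4-(benzyloxy)-3-methoxyphenyl]-7,7-dichloro-3-oxabicyclo[3.2.0]heptan-6-one, via dichloroketene 6 (not isolated)
Conditions: Zn–Cu couple, Cl3CCOCl (slow addition), Et2O–DME, 25 °C
Reagents that add atoms: none
Why: Zinc strips two chlorines from 5 to give dichloroketene 6, whose electrophilic central carbon attacks C3=C4 of 4 in a concerted but asynchronous [2+2] cycloaddition that is suprafacial on the alkene, the C3–C(=O) bond forming slightly ahead of the C4–CCl2 bond. The closest known reaction is the zinc/trichloroacetyl chloride addition of dichloroketene to cyclopentene and to the parent 2,5-dihydrofuran, so the reaction type is established and only the orientation on a 2-aryl substrate is untested. The cyclobutanone ring closes by cycloaddition across the existing C3–C4 ring bond with both new bonds entering from one face, which makes the four/five ring fusion cis by necessity. C3 and C4 become stereocentres under control of the C2 aryl group, which shields its own face so that the ketene arrives on the opposite one and the two-carbon bridge ends trans to the aryl group. The step needs regioselectivity (carbonyl carbon to C3, CCl2 to C4), which rests on the compact sp carbonyl carbon being better accommodated beside the substituted C2 than the CCl2 end with its inward-pointing chlorine, and on positive charge building up at C4 and not beside the more electron-poor aryl-bearing carbon; any regioisomer is removed by chromatography. It also needs chemoselectivity for the alkene over the ring oxygen, which binding of ZnCl2 by dimethoxyethane and slow addition of 5 should secure against ionisation of the allylic benzylic ether and against O-acylation followed by ketene-Claisen rearrangement.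

**Step 4**
Reactants: 7 (1R,4S,5S)-4-[4-(benzyloxy)-3-methoxyphenyl]-7,7-dichloro-3-oxabicyclo[3.2.0]heptan-6-one
Product: 9 (1R,4S,5S)-4-[4-(benzyloxy)-3-methoxyphenyl]-3-oxabicyclo[3.2.0]heptan-6-one, via monochloro ketone 8 (not isolated)
Conditions: Zn dust, AcOH, 25 °C
Reagents that add atoms: none
Why: Zinc in acetic acid reduces α-chloro ketones through zinc enolates that are protonated, one chlorine after the other, and no ring stereocentre is involved because the cis ring fusion cannot invert.

**Step 5**
Reactants: 9 (1R,4S,5S)-4-[4-(benzyloxy)-3-methoxyphenyl]-3-oxabicyclo[3.2.0]heptan-6-one; 10 4-bromo-1,2-dimethoxybenzene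
Product: 11 (1R,4S,5S)-4-[4-(benzyloxy)-3-methoxyphenyl]-7-(3,4-dimethoxyphenyl)-3-oxabicyclo[3.2.0]heptan-6-one (either C7 epimer is usable, exo-aryl expected to prevail)
Conditions: LiN(SiMe3)2 (2.2 equiv), THF, −78 °C; then 10, Pd(dba)2 (5 mol%), t-Bu3P (10 mol%), toluene, −78 → 40 °C
Reagents that add atoms: none
Why: Palladium-catalysed α-arylation of a ketone enolate: the enolate can form only at the CH2 (C7), since enolisation toward the ring-fusion carbon would put a double bond at the bridgehead of the strained bicycle; preforming it with a non-nucleophilic amide keeps free ketone, and hence aldol condensation and alkoxide ring opening, out of the flask; transmetalation to the arylpalladium bromide and reductive elimination make the C7–aryl bond, and the new centre is of no consequence because it ends as CH2.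

**Step 6**
Reactants: 11 (1R,4S,5S)-4-[4-(benzyloxy)-3-methoxyphenyl]-7-(3,4-dimethoxyphenyl)-3-oxabicyclo[3.2.0]heptan-6-one
Product: 12 (1S,5R,8S)-8-[4-(benzyloxy)-3-methoxyphenyl]-4-(3,4-dimethoxyphenyl)-3,7-dioxabicyclo[3.3.0]octan-2-one (C4 epimers; lactone C=O on the bridgehead next to the C8 aryl carbon)
Conditions: mCPBA, NaHCO3, CH2Cl2, 0 °C
Reagents that add atoms: meta-chloroperoxybenzoic acid, O=C(OO)c1cccc(Cl)c1
Why: Baeyer–Villiger oxidation of a strained cyclobutanone is fast at 0 °C, and in the Criegee adduct the secondary benzylic carbon bearing the electron-rich dimethoxyphenyl group should migrate in preference to the ring-fusion carbon, which is deactivated by its neighbouring C–O bond, so oxygen enters between C=O and the benzylic carbon with retention and cuts the temporary bond.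

**Step 7**
Reactants: 12 (1S,5R,8S)-8-[4-(benzyloxy)-3-methoxyphenyl]-4-(3,4-dimethoxyphenyl)-3,7-dioxabicyclo[3.3.0]octan-2-one
Product: 14 (2S,3S,4R)-4-(3,4-dimethoxybenzyl)-2-(4-hydroxy-3-methoxyphenyl)oxolane-3-carboxylic acid, via phenolic lactone 13 (not isolated)
Conditions: H2 (1 atm), Pd/C (10%), EtOAc–EtOH, 20 °C, stopped when 13 is consumed
Reagents that add atoms: none
Why: Catalytic hydrogenolysis should first remove the O-benzyl group and then cleave the acyloxy-substituted benzylic C–O bond of the strained cis-fused lactone, which as a benzylic ester goes ahead of the benzylic alkyl ether C2–O1 of the oxolane, turning the benzylic carbon into CH2 without touching C3 or C4.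

**Step 8**
Reactants: 14 (2S,3S,4R)-4-(3,4-dimethoxybenzyl)-2-(4-hydroxy-3-methoxyphenyl)oxolane-3-carboxylic acid
Product: 15 4'-O-methyllariciresinol, [(2S,3R,4R)-4-(3,4-dimethoxybenzyl)-2-(4-hydroxy-3-methoxyphenyl)oxolan-3-yl]methanol
Conditions: BH3·THF (excess), THF, 0 → 20 °C; aqueous work-up
Reagents that add atoms: none
Why: Borane reduces a carboxylic acid to the primary alcohol through the acyloxyborane, the phenol merely consumes hydride as an aryloxyborane that is hydrolysed on work-up, and C3 keeps its configuration because no enolisable carbonyl intermediate persists.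

**Compound list**
1 | 4-(benzyloxy)-3-methoxyphenol | COc1cc(O)ccc1OCc1ccccc1 | starting material
2 | 4-(benzyloxy)-3-methoxyphenyl trifluoromethanesulfonate | COc1cc(OS(=O)(=O)C(F)(F)F)ccc1OCc1ccccc1 | intermediate
3 | 2,3-dihydrofuran | C1=COCC1 | starting material
4 | (S)-2-[4-(benzyloxy)-3-methoxyphenyl]-2,5-dihydrofuran | COc1cc([C@H]2OCC=C2)ccc1OCc1ccccc1 | intermediate
5 | trichloroacetyl chloride | ClC(Cl)(Cl)C(=O)Cl | starting material
6 | dichloroketene (formed in the flask, not isolated) | ClC(Cl)=C=O | intermediate
7 | (1R,4S,5S)-4-[4-(benzyloxy)-3-methoxyphenyl]-7,7-dichloro-3-oxabicyclo[3.2.0]heptan-6-one | COc1cc([C@H]2OC[C@H]3[C@@H]2C(=O)C3(Cl)Cl)ccc1OCc1ccccc1 | intermediate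
8 | (1R,4S,5S)-4-[4-(benzyloxy)-3-methoxyphenyl]-7-chloro-3-oxabicyclo[3.2.0]heptan-6-one, C7 epimers (not isolated) | COc1cc([C@H]2OC[C@H]3[C@@H]2C(=O)C3Cl)ccc1OCc1ccccc1 | intermediate
9 | (1R,4S,5S)-4-[4-(benzyloxy)-3-methoxyphenyl]-3-oxabicyclo[3.2.0]heptan-6-one | COc1cc([C@H]2OC[C@H]3[C@@H]2C(=O)C3)ccc1OCc1ccccc1 | intermediate
10 | 4-bromo-1,2-dimethoxybenzene | COc1ccc(Br)cc1OC | starting material
11 | (1R,4S,5S)-4-[4-(benzyloxy)-3-methoxyphenyl]-7-(3,4-dimethoxyphenyl)-3-oxabicyclo[3.2.0]heptan-6-one, C7 epimers | COc1cc([C@H]2OC[C@H]3[C@@H]2C(=O)C3c4ccc(OC)c(OC)c4)ccc1OCc1ccccc1 | intermediate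
12 | (1S,5R,8S)-8-[4-(benzyloxy)-3-methoxyphenyl]-4-(3,4-dimethoxyphenyl)-3,7-dioxabicyclo[3.3.0]octan-2-one, C4 epimers | COc1cc([C@H]2OC[C@H]3[C@@H]2C(=O)OC3c4ccc(OC)c(OC)c4)ccc1OCc1ccccc1 | intermediate
13 | (1S,5R,8S)-4-(3,4-dimethoxyphenyl)-8-(4-hydroxy-3-methoxyphenyl)-3,7-dioxabicyclo[3.3.0]octan-2-one, C4 epimers (not isolated) | COc1cc([C@H]2OC[C@H]3[C@@H]2C(=O)OC3c4ccc(OC)c(OC)c4)ccc1O | intermediate
14 | (2S,3S,4R)-4-(3,4-dimethoxybenzyl)-2-(4-hydroxy-3-methoxyphenyl)oxolane-3-carboxylic acid | COc1cc([C@H]2OC[C@H](Cc3ccc(OC)c(OC)c3)[C@@H]2C(=O)O)ccc1O | intermediate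
15 | 4'-O-methyllariciresinol, [(2S,3R,4R)-4-(3,4-dimethoxybenzyl)-2-(4-hydroxy-3-methoxyphenyl)oxolan-3-yl]methanol | COc1cc([C@H]2OC[C@H](Cc3ccc(OC)c(OC)c3)[C@@H]2CO)ccc1O | target

Total step count: 8. Longest linear sequence: 8 steps (1 → 2 → 4 → 7 → 9 → 11 → 12 → 14 → 15).

**Steps most likely to fail**

1. Step 3 (key step). The ketene may add with little orientational preference, because the aryl group lies on the face away from the incoming ketene and distinguishes C3 from C4 only weakly. Zinc salts may also ionise the allylic benzylic ether or promote O-acylation. Fallback, from 4 and back at 12: the cycloaddition is kept, but its other orientation is made productive, so that regioselectivity no longer decides the outcome.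
   - The regioisomeric adduct (1S,2S,5R)-2-[4-(benzyloxy)-3-methoxyphenyl]-7,7-dichloro-3-oxabicyclo[3.2.0]heptan-6-one F1, which carries the carbonyl carbon on C4 of the oxolane, is separated.
   - Zn/AcOH dechlorinates it through the monochloro ketone F2 to the ketone F3.
   - 3,4-Dimethoxyphenyllithium F4 (from 10 and n-BuLi, THF, −78 °C) adds to the carbonyl group to give the tertiary cyclobutanol F5.
   - Dehydration with the Burgess reagent gives the 1-arylcyclobutene F6, whose double bond can form only toward the CH2.
   - Ozonolysis with direct NaBH4 reduction of the ozonide (O3, CH2Cl2–MeOH, −78 °C; NaBH4) opens the four-membered ring to the diol F7. In F7 the former carbonyl carbon is the aryl carbinol on C4 and the former CH2 is the hydroxymethyl group on C3.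
   - TEMPO/PhI(OAc)2 oxidises the primary alcohol and closes the lactol to lactone 12, where the main route resumes.

2. Step 5. The strained ketone may undergo aldol self-condensation, base may attack the α-aryl cyclobutanone with ring opening, or the hindered enolate may transmetalate too slowly. Fallback, from 9 and back at 12 (steps 5 and 6 are both replaced): the aryl group is brought in as a nucleophile after the four-membered ring has been cut.
   - TBSOTf/Et3N converts 9 into the silyl enol ether F8, the only enol derivative the bicycle allows.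
   - Ozonolysis (O3, CH2Cl2, −78 °C; Me2S) cleaves the ring double bond to the silyl ester aldehyde F9.
   - On aqueous work-up F9 loses the silyl group and closes to the cis-fused hydroxy lactone F10.
   - 3,4-Dimethoxyphenylmagnesium bromide F11 (from 10 and Mg; two equivalents, THF, −78 °C) adds to the aldehyde form, and acidification closes lactone 12.

3. Step 7. Over-reduction may occur: once the phenol is free, the benzylic C2–O1 bond of the oxolane may be hydrogenolysed in competition with the lactone C–O bond. Alternatively the reaction may stall at 13 and need forcing conditions. Fallback, from 11 and back at 14 (steps 6 and 7 are replaced): the temporary bond is cut as a C–C bond, so no benzylic C–O bond at that carbon ever has to be hydrogenolysed.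
   - KOH in aqueous tert-butanol at 60 °C adds to the strained carbonyl group of 11, and the tetrahedral adduct expels the benzylic carbanion (retro-Claisen-type ring opening driven by ring strain).
   - This gives the O-benzyl acid (2S,3S,4R)-2-[4-(benzyloxy)-3-methoxyphenyl]-4-(3,4-dimethoxybenzyl)oxolane-3-carboxylic acid F12.
   - A short neutral hydrogenolysis (H2, Pd/C, EtOAc) then removes only the aryl benzyl ether and gives 14.

**Further compounds**
F1 | step 3 | (1S,2S,5R)-2-[4-(benzyloxy)-3-methoxyphenyl]-7,7-dichloro-3-oxabicyclo[3.2.0]heptan-6-one | COc1cc([C@H]2OC[C@H]3[C@@H]2C(Cl)(Cl)C3=O)ccc1OCc1ccccc1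
F2 | step 3 | (1S,2S,5R)-2-[4-(benzyloxy)-3-methoxyphenyl]-7-chloro-3-oxabicyclo[3.2.0]heptan-6-one, C7 epimers | COc1cc([C@H]2OC[C@H]3[C@@H]2C(Cl)C3=O)ccc1OCc1ccccc1
F3 | step 3 | (1S,2S,5R)-2-[4-(benzyloxy)-3-methoxyphenyl]-3-oxabicyclo[3.2.0]heptan-6-one | COc1cc([C@H]2OC[C@H]3[C@@H]2CC3=O)ccc1OCc1ccccc1
F4 | step 3 | 3,4-dimethoxyphenyllithium | [Li]c1ccc(OC)c(OC)c1
F5 | step 3 | (1S,2S,5R)-2-[4-(benzyloxy)-3-methoxyphenyl]-6-(3,4-dimethoxyphenyl)-3-oxabicyclo[3.2.0]heptan-6-ol, C6 epimers | COc1cc([C@H]2OC[C@H]3[C@@H]2CC3(O)c4ccc(OC)c(OC)c4)ccc1OCc1ccccc1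
F6 | step 3 | (1S,2S,5S)-2-[4-(benzyloxy)-3-methoxyphenyl]-6-(3,4-dimethoxyphenyl)-3-oxabicyclo[3.2.0]hept-6-ene | COc1cc([C@H]2OC[C@H]3[C@@H]2C=C3c4ccc(OC)c(OC)c4)ccc1OCc1ccccc1
F7 | step 3 | [(2S,3R,4R)-2-[4-(benzyloxy)-3-methoxyphenyl]-4-[(3,4-dimethoxyphenyl)(hydroxy)methyl]oxolan-3-yl]methanol, carbinol epimers | COc1cc([C@H]2OC[C@H](C(O)c3ccc(OC)c(OC)c3)[C@@H]2CO)ccc1OCc1ccccc1
F8 | step 5 | (1S,2S,5R)-2-[4-(benzyloxy)-3-methoxyphenyl]-7-[(tert-butyldimethylsilyl)oxy]-3-oxabicyclo[3.2.0]hept-6-ene | COc1cc([C@H]2OC[C@H]3[C@@H]2C(O[Si](C)(C)C(C)(C)C)=C3)ccc1OCc1ccccc1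
F9 | step 5 | tert-butyldimethylsilyl (2S,3S,4R)-2-[4-(benzyloxy)-3-methoxyphenyl]-4-formyloxolane-3-carboxylate | COc1cc([C@H]2OC[C@H](C=O)[C@@H]2C(=O)O[Si](C)(C)C(C)(C)C)ccc1OCc1ccccc1
F10 | step 5 | (1S,5R,8S)-8-[4-(benzyloxy)-3-methoxyphenyl]-4-hydroxy-3,7-dioxabicyclo[3.3.0]octan-2-one, C4 epimers | COc1cc([C@H]2OC[C@H]3[C@@H]2C(=O)OC3O)ccc1OCc1ccccc1
F11 | step 5 | 3,4-dimethoxyphenylmagnesium bromide | COc1ccc([Mg]Br)cc1OC
F12 | step 7 | (2S,3S,4R)-2-[4-(benzyloxy)-3-methoxyphenyl]-4-(3,4-dimethoxybenzyl)oxolane-3-carboxylic acid | COc1cc([C@H]2OC[C@H](Cc3ccc(OC)c(OC)c3)[C@@H]2C(=O)O)ccc1OCc1ccccc1
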